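**Retrosynthetic overview**

1. Late steps: the C1–O–C10 vinyl epoxide comes from inverting closure of the C10 tertiary alkoxide onto an activated C1 carbinol. The α-methylene lactone is unmasked from a Mannich base, and the C8 ester is carried from the open-chain stage.
2. Key disconnection: the ten-membered carbocycle (C1–C10) is not closed as such. It arises from a cis-cyclooctene (C1, C2, C5–C10) when the two inner carbons of a 2-(hydroxymethyl)buta-1,3-diene (C3, C4, carrying C15) are inserted into its C2=C5 bond by a silicon-tethered ring-opening/ring-closing metathesis.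
3. Enabling feature: the ring-cis 1,3-diene C2=C3–C4(C15H2OH)=C5 lies between ring carbons C2 and C5, and its C15 oxygen is 1,6-related to the C1 oxygen through C1–C2=C3–C4–C15. So C2/C5 can be the two ends of a cyclooctene double bond, and O1/O15 the two ends of a silaketal that can deliver C3 only to C2.
4. The cyclooctene comes from RCM of an open-chain diene. Its chain comes from conjugate addition of a C8 dithiane anion to (S)-5-(silyloxymethyl)butenolide (C6, C7), 1,3-anti reduction (C8), and dithiane opening of a Sharpless-resolved epoxy alcohol (C10, C1).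
5. Order of ring formation: γ-lactone (chiral pool) → eight-membered carbocycle (RCM) → eight-membered silaketal and ten-membered carbocycle together (key step) → epoxide.

Key step: step 19

Remark: carbons are cited by the germacranolide numbering of the target (C1 and C10 epoxide carbons, C2=C3 and C4=C5 diene, C6 lactone carbinol carbon, C7 ring-fusion carbon, C8 ester carbinol carbon, C9 methylene, C11–C13 lactone carbons with C13 the exocyclic methylene, C14 methyl, C15 hydroxymethyl); compounds 1, 5, 7, 12, 13 and 22 are assumed to be bought.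

**Route**

Step 1
Reactants: 1 methacrolein
Product: 2 rac-2-methylpenta-1,4-dien-3-ol
Conditions: CH2=CHMgBr, THF, −78 → 0 °C; aq. NH4Cl
Reagents that add atoms: vinylmagnesium bromide, C=C[Mg]Br
Why: Grignard 1,2-addition to the enal gives the racemic bis-allylic carbinol, whose single stereocentre (C1) is resolved in step 2.

Step 2
Reactants: 2 rac-2-methylpenta-1,4-dien-3-ol
Product: 3 (1S)-1-[(2R)-2-methyloxiran-2-yl]prop-2-en-1-ol
Conditions: Ti(OiPr)4 (10 mol%), L-(+)-diisopropyl tartrate (15 mol%), t-BuOOH (0.6 equiv), 4 Å MS, CH2Cl2, −20 °C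
Reagents that add atoms: tert-butyl hydroperoxide, CC(C)(C)OO
Why: Sharpless kinetic resolution: with L-(+)-tartrate the (S)-alcohol should be epoxidised fast and erythro-selectively at its electron-richer 1,1-disubstituted alkene (the vinyl group is the mismatched and slower site), so C10 (R) and C1 (S) are set together by the reagent while (R)-2 stays behind.

Step 3
Reactants: 3 (1S)-1-[(2R)-2-methyloxiran-2-yl]prop-2-en-1-ol
Product: 4 tert-butyl(dimethyl)silyl ether of 3
Conditions: TBSCl, imidazole, DMF, 0 → 23 °C
Reagents that add atoms: tert-butyldimethylsilyl chloride, CC(C)(C)[Si](C)(C)Cl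
Why: Standard silylation protects the C1 hydroxyl, so that after epoxide opening only the tertiary C10 hydroxyl, which later directs the reduction at C8, is free.

Step 4
Reactants: 4 tert-butyl(dimethyl)silyl ether of 3; 5 1,3-dithiane
Product: 6 (2R,3S)-3-[(tert-butyldimethylsilyl)oxy]-1-(1,3-dithian-2-yl)-2-methylpent-4-en-2-ol
Conditions: 5, n-BuLi, THF, −30 °C; then 4, DMPU, −30 → 23 °C; aq. NH4Cl
Reagents that add atoms: none
Why: Corey–Seebach umpolung: 2-lithio-1,3-dithiane opens the 2,2-disubstituted epoxide by SN2 attack at its CH2 carbon (C9), which installs C8 as a masked acyl anion and leaves C1 and C10 untouched.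

Step 5
Reactants: 7 (5S)-5-(hydroxymethyl)furan-2(5H)-one
Product: 8 (5S)-5-{[(tert-butyldimethylsilyl)oxy]methyl}furan-2(5H)-one
Conditions: TBSCl, imidazole, CH2Cl2, 0 °C
Reagents that add atoms: tert-butyldimethylsilyl chloride, CC(C)(C)[Si](C)(C)Cl
Why: Routine silylation of the chiral-pool butenolide, whose C6 stereocentre will steer the conjugate addition.

Step 6
Reactants: 6 (2R,3S)-3-[(tert-butyldimethylsilyl)oxy]-1-(1,3-dithian-2-yl)-2-methylpent-4-en-2-ol; 8 (5S)-5-{[(tert-butyldimethylsilyl)oxy]methyl}furan-2(5H)-one
Product: 9 (3R,4S,5S)-3-[(dimethylamino)methyl]-4-(2-substituted 1,3-dithian-2-yl)-5-(silyloxymethyl)oxolan-2-one carrying the (2R,3S) side chain of 6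
Conditions: 6, n-BuLi (2.1 equiv), THF, −30 °C; DMPU, then 8, −78 °C; then CH2=NMe2+ I−, −78 → 0 °C; aq. NH4Cl
Reagents that add atoms: dimethyl(methylidene)ammonium iodide, C=[N+](C)C.[I-]
Why: The O,C-dilithio derivative of 6 should add in the 1,4-sense to butenolide 8 anti to the silyloxymethyl group (Michael addition of a lithiated dithiane, sets C7), and the lactone enolate is trapped anti to the new C7 substituent by the iminium salt (Mannich reaction, sets C11 and masks the later exocyclic methylene group).

Step 7
Reactants: 9 aminomethyl dithianyl lactone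
Product: 10 C8 ketone (β-hydroxy ketone; stereocentres as in 9)
Conditions: PhI(OCOCF3)2, CF3CO2H (1 equiv), MeCN/H2O (9:1), 0 °C; aq. NaHCO3
Reagents that add atoms: water, O
Why: Oxidative dithioacetal hydrolysis with the hypervalent iodine reagent frees the C8 ketone under conditions that spare the vinyl group, the silyl ethers and the protonated amine.

Step 8
Reactants: 10 C8 ketone
Product: 11 C8,C10 anti-diol (C8 R; other stereocentres as in 9)
Conditions: Me4NBH(OAc)3, MeCN/AcOH (1:1), −30 °C
Reagents that add atoms: none
Why: Evans–Saksena reduction: the acetoxyborohydride exchanges onto the tertiary C10 hydroxyl and delivers hydride intramolecularly through a chair-like transition state, which should give the 1,3-anti diol and so the (R) configuration at C8.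

Step 9
Reactants: 12 acetoxyacetone; 13 tert-butyl diethylphosphonoacetate
Product: 14 tert-butyl (2E)-4-acetoxy-3-methylbut-2-enoate
Conditions: NaH, THF, 0 → 23 °C; (E)-isomer separated by chromatography
Reagents that add atoms: none
Why: Horner–Wadsworth–Emmons olefination of the methyl ketone should give mainly the (E)-enoate (ester trans to the larger acetoxymethyl group); the minor (Z)-isomer is removed.

Step 10
Reactants: 14 tert-butyl (2E)-4-acetoxy-3-methylbut-2-enoate
Product: 15 (2E)-4-acetoxy-3-methylbut-2-enoic acid
Conditions: CF3CO2H, CH2Cl2, 0 °C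
Reagents that add atoms: none
Why: Acidolysis of the tert-butyl ester (loss of isobutene) leaves the allylic acetate and the alkene geometry untouched.

Step 11
Reactants: 11 C8,C10 anti-diol; 15 (2E)-4-acetoxy-3-methylbut-2-enoic acid
Product: 16 C8 ester (side chain of the target in place)
Conditions: DCC, DMAP (cat.), CH2Cl2, 0 → 23 °C
Reagents that add atoms: none
Why: Steglich esterification acylates only the secondary C8 hydroxyl, because the C10 hydroxyl is tertiary, and so puts the final side chain in place before any carbocycle is built.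

Step 12
Reactants: 16 C8 ester
Product: 17 C5 primary alcohol
Conditions: HF·pyridine, pyridine, THF, 0 °C
Reagents that add atoms: none
Why: The primary silyl ether is cleaved much faster than the hindered secondary allylic one by buffered HF·pyridine, which frees only the C5 hydroxyl.

Step 13
Reactants: 17 C5 primary alcohol
Product: 18 C5 aldehyde
Conditions: Dess–Martin periodinane, CH2Cl2, 0 → 23 °C
Reagents that add atoms: none
Why: Dess–Martin oxidation gives the α-oxygenated aldehyde under non-basic conditions, so C6 should not epimerise.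

Step 14
Reactants: 18 C5 aldehyde
Product: 19 open-chain diene (vinyl groups on C6 and C1)
Conditions: CH2I2, Zn, Ti(OiPr)4, THF, 23 °C
Reagents that add atoms: diiodomethane, ICI
Why: Takai-type methylenation with the zinc gem-dimetal reagent is selective for aldehydes over esters and lactones and is not basic, so C6 and the C8 ester survive.

Step 15
Reactants: 19 open-chain diene
Product: 20 cis-cyclooctene trans-fused to the γ-lactone (C1 silyl ether)
Conditions: second-generation Grubbs catalyst (5 mol%), (+)-camphorsulfonic acid (1.05 equiv), CH2Cl2 (2 mM), 40 °C; aq. NaHCO3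
Reagents that add atoms: none
Why: Ring-closing metathesis of the two monosubstituted vinyl groups closes the eight-membered carbocycle, necessarily with a cis double bond, helped by the trans-disposed lactone substituents and the fully substituted C10; the amine is kept as its sulfonate salt so that it does not bind ruthenium.

Step 16
Reactants: 20 cis-cyclooctene (C1 silyl ether)
Product: 21 cyclooctenol (free C1 hydroxyl)
Conditions: HF·pyridine, pyridine, THF, 23 °C
Reagents that add atoms: none
Why: Fluoride-mediated desilylation frees the C1 hydroxyl, the anchor for the tether, without touching the esters.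

Step 17
Reactants: 22 2-methyl-2-vinyloxirane
Product: 23 2-methylidenebut-3-en-1-ol
Conditions: LiN(iPr)2, Et2O, 0 → 23 °C; aq. NH4Cl
Reagents that add atoms: none
Why: Base-promoted isomerisation of the epoxide to the allylic alcohol (β-elimination by deprotonation of the methyl group) gives the 2-substituted butadiene alcohol in one step.

Step 18
Reactants: 21 cyclooctenol; 23 2-methylidenebut-3-en-1-ol
Product: 25 diisopropylsilaketal linking O1 of the cyclooctene to the dienol, via chlorosilane 24 (not isolated)
Conditions: 23, iPr2SiCl2 (3 equiv), imidazole, CH2Cl2, 0 °C; volatiles removed; then 21, imidazole, DMAP (cat.), DMF, 23 °C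
Reagents that add atoms: dichlorodiisopropylsilane, CC(C)[Si](Cl)(Cl)C(C)C
Why: Stepwise silaketal formation: the primary dienol is converted into the monochlorosilane, which then silylates the secondary C1 hydroxyl of 21 while the tertiary C10 hydroxyl does not react.

Step 19
Reactants: 25 tethered cyclooctene silaketal
Product: 26 ten-membered (2Z,4-ring-cis) diene bridged by the O1–Si–O15 silaketal
Conditions: second-generation Hoveyda–Grubbs catalyst (15 mol%), (+)-camphorsulfonic acid (1.05 equiv), toluene (1 mM), 80 °C, argon sparge; aq. NaHCO3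
Reagents that add atoms: none
Why: Proposed new method: the ruthenium methylidene exchanges first with the monosubstituted vinyl group of the tethered 2-substituted buta-1,3-diene, the resulting alkylidene opens the strained cis-cyclooctene intramolecularly so that the diene CH carbon (C3) is joined to C2 and ruthenium is passed to C5, and this alkylidene closes onto the 1,1-disubstituted diene terminus (C4), giving back the methylidene and ethene overall, so that the two inner diene carbons are inserted into the former C2=C5 bond. The closest known reaction types are ring-rearrangement metathesis of cycloalkenes that carry a tethered alkene, temporary-silicon-tethered ring-closing metathesis and ene–diene ring-closing metathesis; their combination as a two-carbon ring expansion is what is new. Two rings are closed, the eight-membered 1,3-dioxa-2-silacyclooctene by ring-closing metathesis between C2 and C3 and the ten-membered carbocycle by ring-closing metathesis between C5 and C4, while the eight-membered carbocycle is opened. No stereocentre is formed; the C2=C3 bond is held cis by the eight-membered silaketal ring, and the C4=C5 bond is expected to be ring-cis because a trans double bond in this bridged ten-membered diene would be much more strained and the metathesis is reversible. The step needs regioselectivity (C3 to C2, C4 to C5) and must outrun oligomerisation: the first is secured by the silicon tether on the C1 oxygen, which reaches only C2, and by the faster reaction of the monosubstituted vinyl group, the second by high dilution and the ring strain of the cyclooctene. The amine is masked as its sulfonate salt, and the trisubstituted enoate and the ester groups should be inert to the catalyst.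

Step 20
Reactants: 26 bridged ten-membered diene silaketal
Product: 27 C1,C10,C15 triol
Conditions: HF·pyridine, pyridine, THF, 0 °C
Reagents that add atoms: none
Why: Buffered HF cleaves the silaketal and releases the C1 and C15 hydroxyls without opening the lactone or the esters.

Step 21
Reactants: 27 C1,C10,C15 triol
Product: 28 C15 tert-butyldimethylsilyl ether
Conditions: TBSCl (1.05 equiv), imidazole, CH2Cl2, −20 °C
Reagents that add atoms: tert-butyldimethylsilyl chloride, CC(C)(C)[Si](C)(C)Cl
Why: The primary allylic C15 hydroxyl should be silylated selectively over the hindered secondary C1 hydroxyl, so that only C1 can be activated next.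

Step 22
Reactants: 28 C15 tert-butyldimethylsilyl ether
Product: 30 C1–C10 vinyl epoxide (C15 silyl ether), via C1 mesylate 29 (not isolated)
Conditions: MsCl, Et3N, CH2Cl2, −40 °C; then DBU, −40 → 0 °C
Reagents that add atoms: none
Why: Selective mesylation of the secondary allylic C1 hydroxyl (the tertiary C10 hydroxyl does not react) and base-induced 3-exo-tet SN2 closure by the C10 alkoxide invert C1 and should give the trans-substituted vinyl epoxide with the target configuration at C1 and C10.

Step 23
Reactants: 30 C1–C10 vinyl epoxide (C15 silyl ether)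
Product: 31 C15 alcohol (Mannich base of the target)
Conditions: Bu4NF, AcOH (1:1), THF, 0 → 23 °C
Reagents that add atoms: none
Why: Acetic-acid-buffered fluoride removes the primary silyl ether without opening the vinyl epoxide or cleaving the esters.

Step 24
Reactants: 31 C15 alcohol (Mannich base of the target)
Product: 33 target CNP0292814.2, via trimethylammonium iodide 32 (not isolated)
Conditions: MeI, MeCN, 23 °C; then aq. NaHCO3, EtOAc
Reagents that add atoms: none
Why: Exhaustive N-methylation followed by E1cB loss of trimethylamine (Hofmann-type elimination of the Mannich base) unveils the α-methylene lactone under conditions that leave the vinyl epoxide, the esters and the allylic alcohol untouched.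

**Compound list**

1 | methacrolein (2-methylprop-2-enal) | CC(=C)C=O | starting material
2 | rac-2-methylpenta-1,4-dien-3-ol | C=CC(O)C(C)=C | intermediate
3 | (1S)-1-[(2R)-2-methyloxiran-2-yl]prop-2-en-1-ol | C=C[C@H](O)[C@@]1(C)CO1 | intermediate
4 | tert-butyl(dimethyl){[(1S)-1-[(2R)-2-methyloxiran-2-yl]prop-2-en-1-yl]oxy}silane | C=C[C@H](O[Si](C)(C)C(C)(C)C)[C@@]1(C)CO1 | intermediate
5 | 1,3-dithiane | C1CSCSC1 | starting material
6 | (2R,3S)-3-[(tert-butyldimethylsilyl)oxy]-1-(1,3-dithian-2-yl)-2-methylpent-4-en-2-ol | C=C[C@H](O[Si](C)(C)C(C)(C)C)[C@](C)(O)CC1SCCCS1 | intermediate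
7 | (5S)-5-(hydroxymethyl)furan-2(5H)-one | OC[C@H]1OC(=O)C=C1 | starting material
8 | (5S)-5-{[(tert-butyldimethylsilyl)oxy]methyl}furan-2(5H)-one | CC(C)(C)[Si](C)(C)OC[C@H]1OC(=O)C=C1 | intermediate
9 | (3R,4S,5S)-5-{[(tert-butyldimethylsilyl)oxy]methyl}-4-{2-[(2R,3S)-3-[(tert-butyldimethylsilyl)oxy]-2-hydroxy-2-methylpent-4-en-1-yl]-1,3-dithian-2-yl}-3-[(dimethylamino)methyl]oxolan-2-one | O=C1O[C@H](CO[Si](C)(C)C(C)(C)C)[C@@H](C2(C[C@@](C)(O)[C@@H](O[Si](C)(C)C(C)(C)C)C=C)SCCCS2)[C@@H]1CN(C)C | intermediate
10 | C8 ketone: dithiane of 9 replaced by C=O, stereocentres as in 9 | O=C1O[C@H](CO[Si](C)(C)C(C)(C)C)[C@@H](C(=O)C[C@@](C)(O)[C@@H](O[Si](C)(C)C(C)(C)C)C=C)[C@@H]1CN(C)C | intermediate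
11 | C8,C10 anti-diol: (8R)-alcohol of 10, other stereocentres as in 9 | O=C1O[C@H](CO[Si](C)(C)C(C)(C)C)[C@@H]([C@H](O)C[C@@](C)(O)[C@@H](O[Si](C)(C)C(C)(C)C)C=C)[C@@H]1CN(C)C | intermediate
12 | acetoxyacetone (2-oxopropyl acetate) | CC(=O)COC(C)=O | starting material
13 | tert-butyl diethylphosphonoacetate | CCOP(=O)(CC(=O)OC(C)(C)C)OCC | starting material
14 | tert-butyl (2E)-4-acetoxy-3-methylbut-2-enoate | CC(=O)OC/C(C)=C/C(=O)OC(C)(C)C | intermediate
15 | (2E)-4-acetoxy-3-methylbut-2-enoic acid | CC(=O)OC/C(C)=C/C(=O)O | intermediate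
16 | C8 (2E)-4-acetoxy-3-methylbut-2-enoate of 11 | O=C1O[C@H](CO[Si](C)(C)C(C)(C)C)[C@@H]([C@H](OC(=O)/C=C(\C)COC(C)=O)C[C@@](C)(O)[C@@H](O[Si](C)(C)C(C)(C)C)C=C)[C@@H]1CN(C)C | intermediate
17 | C5 primary alcohol: primary silyl ether of 16 cleaved | O=C1O[C@H](CO)[C@@H]([C@H](OC(=O)/C=C(\C)COC(C)=O)C[C@@](C)(O)[C@@H](O[Si](C)(C)C(C)(C)C)C=C)[C@@H]1CN(C)C | intermediate
18 | C5 aldehyde | O=C1O[C@H](C=O)[C@@H]([C@H](OC(=O)/C=C(\C)COC(C)=O)C[C@@](C)(O)[C@@H](O[Si](C)(C)C(C)(C)C)C=C)[C@@H]1CN(C)C | intermediate
19 | open-chain diene: vinyl groups on C6 and C1 | O=C1O[C@H](C=C)[C@@H]([C@H](OC(=O)/C=C(\C)COC(C)=O)C[C@@](C)(O)[C@@H](O[Si](C)(C)C(C)(C)C)C=C)[C@@H]1CN(C)C | intermediate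
20 | cis-cyclooctene trans-fused to the γ-lactone, C1 silyl ether, C10 tertiary alcohol, C8 ester | O=C1O[C@@H]2/C=C\[C@H](O[Si](C)(C)C(C)(C)C)[C@](C)(O)C[C@@H](OC(=O)/C=C(\C)COC(C)=O)[C@H]2[C@@H]1CN(C)C | intermediate
21 | cyclooctenol: C1 hydroxyl of 20 free | O=C1O[C@@H]2/C=C\[C@H](O)[C@](C)(O)C[C@@H](OC(=O)/C=C(\C)COC(C)=O)[C@H]2[C@@H]1CN(C)C | intermediate
22 | 2-methyl-2-vinyloxirane | CC1(C=C)CO1 | starting material
23 | 2-methylidenebut-3-en-1-ol | C=CC(=C)CO | intermediate
24 | chloro(diisopropyl)[(2-methylidenebut-3-en-1-yl)oxy]silane | C=CC(=C)CO[Si](Cl)(C(C)C)C(C)C | intermediate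
25 | diisopropylsilaketal of 21 (O1) and 23 | O=C1O[C@@H]2/C=C\[C@H](O[Si](C(C)C)(C(C)C)OCC(=C)C=C)[C@](C)(O)C[C@@H](OC(=O)/C=C(\C)COC(C)=O)[C@H]2[C@@H]1CN(C)C | intermediate
26 | ten-membered diene bridged by the O1–Si(iPr)2–O15 silaketal | O=C1O[C@@H]2/C=C(CO[Si](C(C)C)(C(C)C)O3)\C=C/[C@H]3[C@](C)(O)C[C@@H](OC(=O)/C=C(\C)COC(C)=O)[C@H]2[C@@H]1CN(C)C | intermediate
27 | C1,C10,C15 triol of the ten-membered diene | O=C1O[C@@H]2/C=C(CO)\C=C/[C@H](O)[C@](C)(O)C[C@@H](OC(=O)/C=C(\C)COC(C)=O)[C@H]2[C@@H]1CN(C)C | intermediate
28 | C15 tert-butyldimethylsilyl ether of 27 | O=C1O[C@@H]2/C=C(CO[Si](C)(C)C(C)(C)C)\C=C/[C@H](O)[C@](C)(O)C[C@@H](OC(=O)/C=C(\C)COC(C)=O)[C@H]2[C@@H]1CN(C)C | intermediate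
29 | C1 methanesulfonate of 28 | O=C1O[C@@H]2/C=C(CO[Si](C)(C)C(C)(C)C)\C=C/[C@H](OS(C)(=O)=O)[C@](C)(O)C[C@@H](OC(=O)/C=C(\C)COC(C)=O)[C@H]2[C@@H]1CN(C)C | intermediate
30 | (1R,10R) vinyl epoxide, C15 silyl ether, C11 dimethylaminomethyl | O=C1O[C@@H]2/C=C(CO[Si](C)(C)C(C)(C)C)\C=C/[C@H]3O[C@]3(C)C[C@@H](OC(=O)/C=C(\C)COC(C)=O)[C@H]2[C@@H]1CN(C)C | intermediate
31 | C15 alcohol: 11,13-dihydro-13-(dimethylamino) derivative of the target | O=C1O[C@@H]2/C=C(CO)\C=C/[C@H]3O[C@]3(C)C[C@@H](OC(=O)/C=C(\C)COC(C)=O)[C@H]2[C@@H]1CN(C)C | intermediate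
32 | trimethylammonium iodide of 31 | O=C1O[C@@H]2/C=C(CO)\C=C/[C@H]3O[C@]3(C)C[C@@H](OC(=O)/C=C(\C)COC(C)=O)[C@H]2[C@@H]1C[N+](C)(C)C.[I-] | intermediate
33 | CNP0292814.2 | C=C1C(=O)O[C@@H]2/C=C(CO)\C=C/[C@H]3O[C@]3(C)C[C@@H](OC(=O)/C=C(\C)COC(C)=O)[C@@H]12 | target

**Step count and risks**

Total step count: 24. Longest linear sequence: 20 steps (steps 1–4, 6–8, 11–16, 18–24).

Steps most likely to fail:

1. Step 19 (key step). The risk is that the hindered ring alkene is not opened by the tethered alkylidene, or that intermolecular metathesis outruns the closure of the ten-membered ring. The fallback gives up the ring expansion and closes both rings directly on the open-chain precursor with known reaction types. It sets out from 19: HF·pyridine frees the C1 hydroxyl to give the open-chain C1 alcohol F1. F1 is tethered with 23 and iPr2SiCl2 as in step 18 to the open-chain silaketal F2. Second-generation Grubbs catalyst closes the eight-membered silaketal first by temporary-silicon-tethered ring-closing metathesis between the C1 vinyl group and the monosubstituted diene terminus, giving the monocyclic silaketal triene F3. Ene–diene ring-closing metathesis of the C6 vinyl group onto the 1,1-disubstituted diene terminus (second-generation Hoveyda–Grubbs catalyst, toluene, 80 °C, high dilution) then closes the ten-membered ring, and the route is rejoined at 26.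

2. Step 6. The risk is proton transfer from the butenolide to the hindered O,C-dilithio species, or addition in the 1,2-sense, so that the three-component coupling stalls. The fallback replaces the dianion cascade by a protected, stepwise sequence. It sets out from 6: Et3SiOTf and 2,6-lutidine give the tertiary triethylsilyl ether F4. Its monolithio derivative (t-BuLi, THF/DMPU, −78 °C) adds to 8, and protonation gives the conjugate adduct F5. A separate Mannich reaction of the lactone enolate (LiN(SiMe3)2, then CH2=NMe2+ I−) gives the silyl-protected Mannich base F6. AcOH/THF/H2O removes the tertiary triethylsilyl group, and the route is rejoined at 9.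

3. Step 22. The risk is ionisation of the doubly allylic C1 sulfonate before ring closure, with loss of configuration, SN2′ capture or elimination. The fallback avoids a sulfonate altogether: 28 is cyclodehydrated under Mitsunobu conditions (PPh3, diisopropyl azodicarboxylate, toluene, 0 °C). The less hindered secondary C1 hydroxyl is activated as the oxyphosphonium ion and displaced with inversion by the tertiary C10 hydroxyl. This sets out from 28 and comes back at 30 without any new compound.

Further compounds
F1 | step 19 | open-chain C1 alcohol (silyl ether of 19 cleaved) | O=C1O[C@H](C=C)[C@@H]([C@H](OC(=O)/C=C(\C)COC(C)=O)C[C@@](C)(O)[C@@H](O)C=C)[C@@H]1CN(C)C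
F2 | step 19 | open-chain diisopropylsilaketal of F1 and 23 | O=C1O[C@H](C=C)[C@@H]([C@H](OC(=O)/C=C(\C)COC(C)=O)C[C@@](C)(O)[C@@H](O[Si](C(C)C)(C(C)C)OCC(=C)C=C)C=C)[C@@H]1CN(C)C
F3 | step 19 | monocyclic eight-membered silaketal triene (C2=C3 closed, C6 vinyl and C4 methylidene free) | O=C1O[C@H](C=C)[C@@H]([C@H](OC(=O)/C=C(\C)COC(C)=O)C[C@@](C)(O)[C@H]2O[Si](C(C)C)(C(C)C)OCC(=C)/C=C\2)[C@@H]1CN(C)C
F4 | step 6 | tertiary triethylsilyl ether of 6 | C=C[C@H](O[Si](C)(C)C(C)(C)C)[C@](C)(O[Si](CC)(CC)CC)CC1SCCCS1
F5 | step 6 | conjugate adduct of lithiated F4 and 8 (C11 unsubstituted) | O=C1O[C@H](CO[Si](C)(C)C(C)(C)C)[C@@H](C2(C[C@@](C)(O[Si](CC)(CC)CC)[C@@H](O[Si](C)(C)C(C)(C)C)C=C)SCCCS2)C1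
F6 | step 6 | C10 triethylsilyl ether of 9 | O=C1O[C@H](CO[Si](C)(C)C(C)(C)C)[C@@H](C2(C[C@@](C)(O[Si](CC)(CC)CC)[C@@H](O[Si](C)(C)C(C)(C)C)C=C)SCCCS2)[C@@H]1CN(C)C
F0 | step 22 | none | none
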